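(The numbers of this flask are those of an exercise; no experiment stands behind them.)

A one-step world is easy: J adds to X, the number of chains stands from the first moment, and the length is monomer over chains. Here the chains start while others already grow, and the two recipes differ in J.

in all of them: D 2.50 mM; G 0.41 mM; time 25 s
- Friday's: J 0.050 M
- Saturday's: J 0.012 M

    J + G → J.G (k1 = 0.76 L mol⁻¹ s⁻¹)
    J + X → Z + X, rate k2*[X]*[J] (k2 = 3500 L mol⁻¹ s⁻¹)
    D + J → D.J (k3 = 19 L mol⁻¹ s⁻¹)
    J + G → X + Z (k4 = 1.0 L mol⁻¹ s⁻¹)

- which of the two ends with the longer chains by the average number of monomer units in a chain (chains begun, living or dead) ("neither" if they lie within 10%) (Friday's / Saturday's / neither)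
- average number of monomer units in a chain (chains begun, living or dead) at the end, Friday's
- average number of monomer units in a chain (chains begun, living or dead) at the end, Saturday's

I divide the rate of the step making X by the rate of growth. Time and c(J) drop out: each unit of Z brings new X in proportion to c(G)/c(X), with factor 2.86 × 10⁻⁴, the start constant over the growth constant. So c(X) is the root of 2 × factor × c(G) × Z, if c(G) holds still.

With J as charged, D has a half-life of 0.73 s on Friday's and 3.04 s on Saturday's, both shorter than 25 s, so as a rough budget I take charged J less charged D for Z: 47.5 mM on Friday's, 9.50 mM on Saturday's. J.G holds no Z, so I count X as the chains; each X costs 1.76 G, counting the G lost to J.G.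

The first extreme holds c(G) at its charge. This gives c(X) of 0.105 mM on Friday's and the slow-start length, budget over that X, 450; Saturday's gives 0.0472 mM and 201. The second extreme holds c(G) at the lowest that the first extreme's c(X) allows, 0.224 mM on Friday's and 0.327 mM on Saturday's, giving lengths 609 and 225. I expect the real c(G) between these two values in each flask, and so the length between its two extremes. I commit to the middles: 529 for Friday's and 213 for Saturday's.

The forecast names Friday's as the longer, with 298 (270 to 330) for Friday's and 121 (105 to 135) for Saturday's; its maker writes “I counted the J.G formed in step (1) as dead chains begun alongside X”, where I count X.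

The simulation gives Friday's as the longer, with 526 for Friday's and 212 for Saturday's; Friday's Z over X after 25.0 s is 526. A neighbour of Friday's has 0.0010 M of G. The slow-start length scales to 288, with c(X) 0.165 mM; lowest c(G) is 0.710 mM, the upper length 342, the middle 315. That neighbour gives 319.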